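At the reading, 12 min after the charge, two numbers are wanted from this flask.

substrate 0.13 M; partner 1.20 equiv; scavenger 0.500 equiv; protic impurity 0.0650 M; time 12 min

    partner + released group ⇌ idle adduct, settled at all times (K1 = 2.3 M⁻¹)
    partner + protic impurity → quenched reagent (k2 = 0.041 M⁻¹ s⁻¹)
    scavenger + released group → scavenged by-product (k3 = 1.6 M⁻¹ s⁻¹)
    intermediate ⇌ target + released group (K4 = 0.12 M, k4 = 0.015 s⁻¹)
    substrate + partner ⇌ intermediate (K5 = 210 M⁻¹, k5 = 0.046 M⁻¹ s⁻¹)
    target + released group → side product (k6 = 0.0048 M⁻¹ s⁻¹)

- what is said of released group includes idle adduct
- run time (flask): 12 min

1. part of the substrate that has reacted at 12 min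
2. share of the unused partner that is free and not bound as idle adduct, at 12 min

- In fractions of the substrate charge, the partner's 1.20 meets a pool of 1.50 made of substrate and protic impurity, so the partner is the limiting reagent of that pool.
- The substrate's constant is 1.12 times the impurity's, so as a first reckoning both lose about the same fraction of themselves, and partner over pool gives 80.0%, the shared ceiling.
- Letting the impurity lag by the ratio of the constants lifts the bound from above to 81.9%.
- For a bound from below, both consumers get the smaller constant and the forward steps alone are counted, with the substrate step far forward at 33.
- Pool and partner then differ by a fixed 0.300 of the charge, and their ratio falls by a factor 0.316 in the run, which gives 73.2%.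
- The free share of unused partner is one over one plus the step-one constant times the free released group.
- Scavenger takes released group in about 0.11 min, faster than the impurity takes partner, so with conversion held under the bound from above, at most 0.319 of the charge stays unscavenged, and the free share stands above 91.3%.
- The forecast, 74% and 96%, reasons that the partner is “shared almost evenly between the substrate and the protic impurity”, and both numbers lie inside these bounds.
- The flask gives 74.4% and 96.3%, inside both bounds. Its conversion stands 5.6 percentage points under the shared ceiling, with 7.94% of the charged partner still free at 12.0 min. For the neighbour flask with 0.11 M of protic impurity, the pool grows and the ceiling drops to 65.0%. That neighbour flask reaches 64.6%, with 2.90% of its partner left.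

(The numbers were drawn at random within sensible limits; the flask was simulated.)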